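Cuts, last to first: the O3'–benzyl bond and the O5–CH2–O6 bridge (protecting groups only), then C4a–C4, C4–C3 and O1–C2. These three cuts take ring C apart into an ortho-iodophenol (ring A), CO (C4) and an arylacetylene (C3, C2, ring B).
Enabling feature: the ring A phenol bears oxygen on C5, C6, C7, C8 and C8a. C4a, between the C8a hydroxyl and the C5 oxygen of the 5,6-dioxole, holds the only ring hydrogen, so iodination has one possible site, the carbon that must bond to C4.
Ring A comes from dillapiole, which already has the 7,8-dimethoxy/5,6-dioxole pattern. Its allyl-bearing carbon is degraded to C8a–OH by isomerisation, ozonolysis and Baeyer–Villiger oxidation. Ring B with C2/C3 comes from isovanillin by benzylation and alkyne homologation.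
Forward order: rings A and B are bought. Ring C is the only ring built and closes in one palladium-catalysed three-component step. One BCl3 step then frees the 5-, 6- and 3'-hydroxyls.
Stereochemistry: there is none to set, because the target is a flat, achiral flavone.

Key step: step 7

Remark: the target has no stereocentre, stereogenic axis or configured double bond, so the achiral compound itself meets the demand for a single enantiomer; dillapiole is taken as a purchasable essential-oil constituent.

Step 1
Reactants: 1 dillapiole (4,5-dimethoxy-6-(prop-2-en-1-yl)-1,3-benzodioxole)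
Product: 2 (E)-isodillapiole (4,5-dimethoxy-6-[(E)-prop-1-en-1-yl]-1,3-benzodioxole)
Conditions: KOH, n-BuOH, reflux
Reagents that add atoms: none
Why: Base-mediated allylbenzene-to-propenylbenzene isomerisation (1,3-prototropic shift) is driven by conjugation with the electron-rich ring and favours the E-alkene, whose geometry is erased again in step 2.

Step 2
Reactants: 2 (E)-isodillapiole
Product: 4 6,7-dimethoxy-1,3-benzodioxole-5-carbaldehyde, via secondary ozonide 3 (not isolated)
Conditions: O3, CH2Cl2, −78 °C (Sudan III end-point); then Me2S, −78 °C to rt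
Reagents that add atoms: ozone, [O-][O+]=O
Why: In this ozonolysis (Criegee mechanism) with reductive work-up the styrenyl double bond reacts far faster than the arene, and the dye end-point keeps surplus ozone away from the electron-rich ring.

Step 3
Reactants: 4 6,7-dimethoxy-1,3-benzodioxole-5-carbaldehyde
Product: 6 6,7-dimethoxy-1,3-benzodioxol-5-ol, via aryl formate 5 (not isolated)
Conditions: mCPBA (1.2 equiv), CH2Cl2, 0 °C to rt; aq. Na2S2O3/NaHCO3 wash; crude 5 in MeOH, HCl (cat.), rt, Ar
Reagents that add atoms: meta-chloroperoxybenzoic acid, OOC(=O)c1cccc(Cl)c1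
Why: In this Baeyer–Villiger (Dakin-type) oxidation the aryl group, pushed by its ortho- and para-oxygen donors, migrates in preference to hydride, and acid-catalysed transesterification of the formate frees the oxidation-prone phenol without base, air or residual peracid.

Step 4
Reactants: 6 6,7-dimethoxy-1,3-benzodioxol-5-ol
Product: 7 4-iodo-6,7-dimethoxy-1,3-benzodioxol-5-ol
Conditions: NIS (1.05 equiv), MeCN, 0 °C, dark
Reagents that add atoms: N-iodosuccinimide, O=C1CCC(=O)N1I
Why: In this electrophilic aromatic iodination C4 is the only ring carbon that carries hydrogen and lies ortho to the free hydroxyl, so neither a regioisomer nor a second iodination is possible, and a mild I+ donor in the cold limits oxidation of the phenol.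

Step 5
Reactants: 8 isovanillin (3-hydroxy-4-methoxybenzaldehyde); 9 benzyl bromide
Product: 10 3-(benzyloxy)-4-methoxybenzaldehyde
Conditions: K2CO3, DMF, 60 °C
Reagents that add atoms: benzyl bromide (9), BrCc1ccccc1
Why: Williamson ether synthesis should alkylate the single phenol cleanly, since the non-enolisable aldehyde is inert to carbonate.

Step 6
Reactants: 10 3-(benzyloxy)-4-methoxybenzaldehyde
Product: 11 2-(benzyloxy)-4-ethynyl-1-methoxybenzene
Conditions: dimethyl (1-diazo-2-oxopropyl)phosphonate, K2CO3, MeOH, rt
Reagents that add atoms: dimethyl (1-diazo-2-oxopropyl)phosphonate (Ohira–Bestmann reagent), COP(=O)(OC)C(=[N+]=[N-])C(C)=O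
Why: The Seyferth–Gilbert homologation in its Ohira–Bestmann form turns non-enolisable aryl aldehydes into terminal alkynes under carbonate/methanol, which leaves benzyl and methyl ethers untouched.

Step 7
Reactants: 7 4-iodo-6,7-dimethoxy-1,3-benzodioxol-5-ol; 11 2-(benzyloxy)-4-ethynyl-1-methoxybenzene; 12 carbon monoxide
Product: 15 3'-(benzyloxy)-7,8,4'-trimethoxy-5,6-(methylenedioxy)flavone, via hydroxyaryl ynone 13 (not isolated), via diethylamino enone 14 (not isolated)
Conditions: PdCl2(dppf) (5 mol %), CO (20 bar), Et2NH, 120 °C, autoclave, no copper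
Reagents that add atoms: carbon monoxide (12), [C-]#[O+]
Why: Pd(0) should insert into the C4a–I bond of 7, CO then migrates in, and the acylpalladium meets the acetylide that diethylamine frees from 11, so that reductive elimination delivers ynone 13 with C4a–C4 and C4–C3 in place. Diethylamine next adds to the ring-B-bearing alkyne carbon of 13 to give the push–pull enone 14, and the C8a hydroxyl displaces the amine there by addition–elimination, which makes O1–C2. The closest known reaction type is the carbonylative Sonogashira annulation of 2-iodophenols and terminal arylacetylenes in a secondary amine, an established flavone synthesis applied here to an iodide with oxygen on both neighbouring carbons. Ring C, the only ring formed, closes 6-endo-trig on 14, and the rival 5-exo-dig attack of a phenoxide on the carbonyl-side alkyne carbon of 13 (aurone mode) is pre-empted because amine addition comes first and leaves only C2 electrophilic. No stereocentre arises. The step also needs CO insertion to outrun CO-free alkynylation and amide formation, which copper-free conditions, CO pressure, chelating dppf and the fast migration of an electron-rich aryl group should secure, and it needs closure through O8a alone, which the substrate guarantees because O5 is held in the small, tied-back dioxole that also keeps the flank of the iodide open.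

Step 8
Reactants: 15 3'-(benzyloxy)-7,8,4'-trimethoxy-5,6-(methylenedioxy)flavone
Product: 17 5,6,3'-trihydroxy-7,8,4'-trimethoxyflavone, via boron-bound chloromethyl ether 16 (not isolated)
Conditions: BCl3 (5 equiv), CH2Cl2, −78 to 0 °C; then 1 M aq. HCl, THF, rt, Ar
Reagents that add atoms: none
Why: In this boron trichloride ether cleavage, boron held between the C4 carbonyl and O5 opens the O5–CH2 bond of the acetal (an oxocarbenium-forming cleavage that BCl3 is known to prefer over aryl methyl ether cleavage), the benzyl ether leaves as benzyl chloride with no ring A C–H available for Friedel–Crafts benzylation, and the three methoxyls, none peri to the carbonyl, should outlast the reagent at or below 0 °C before aqueous acid hydrolyses the O–B bonds and the chloromethyl ether of 16.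

Compound list
1 | dillapiole, 4,5-dimethoxy-6-(prop-2-en-1-yl)-1,3-benzodioxole | C=CCc1cc2OCOc2c(OC)c1OC | starting material
2 | (E)-isodillapiole, 4,5-dimethoxy-6-[(E)-prop-1-en-1-yl]-1,3-benzodioxole | C/C=C/c1cc2OCOc2c(OC)c1OC | intermediate
3 | 3-(6,7-dimethoxy-1,3-benzodioxol-5-yl)-5-methyl-1,2,4-trioxolane (secondary ozonide, cis/trans mixture, racemic, both centres destroyed in the same step) | CC1OOC(O1)c1cc2OCOc2c(OC)c1OC | intermediate (not isolated)
4 | 6,7-dimethoxy-1,3-benzodioxole-5-carbaldehyde | O=Cc1cc2OCOc2c(OC)c1OC | intermediate
5 | 6,7-dimethoxy-1,3-benzodioxol-5-yl formate | O=COc1cc2OCOc2c(OC)c1OC | intermediate (not isolated)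
6 | 6,7-dimethoxy-1,3-benzodioxol-5-ol | Oc1cc2OCOc2c(OC)c1OC | intermediate
7 | 4-iodo-6,7-dimethoxy-1,3-benzodioxol-5-ol | COc1c(O)c(I)c2OCOc2c1OC | intermediate
8 | isovanillin, 3-hydroxy-4-methoxybenzaldehyde | COc1ccc(C=O)cc1O | starting material
9 | benzyl bromide | BrCc1ccccc1 | starting material
10 | 3-(benzyloxy)-4-methoxybenzaldehyde | COc1ccc(C=O)cc1OCc1ccccc1 | intermediate
11 | 2-(benzyloxy)-4-ethynyl-1-methoxybenzene | C#Cc1ccc(OC)c(OCc2ccccc2)c1 | intermediate
12 | carbon monoxide | [C-]#[O+] | starting material
13 | 3-[3-(benzyloxy)-4-methoxyphenyl]-1-(5-hydroxy-6,7-dimethoxy-1,3-benzodioxol-4-yl)prop-2-yn-1-one | COc1ccc(C#CC(=O)c2c(O)c(OC)c(OC)c3OCOc23)cc1OCc1ccccc1 | intermediate (not isolated)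
14 | (E)-3-[3-(benzyloxy)-4-methoxyphenyl]-3-(diethylamino)-1-(5-hydroxy-6,7-dimethoxy-1,3-benzodioxol-4-yl)prop-2-en-1-one (push–pull alkene, geometry of no consequence) | CCN(CC)/C(=C/C(=O)c1c(O)c(OC)c(OC)c2OCOc12)c1ccc(OC)c(OCc2ccccc2)c1 | intermediate (not isolated)
15 | 3'-(benzyloxy)-7,8,4'-trimethoxy-5,6-(methylenedioxy)flavone | COc1ccc(-c2cc(=O)c3c4OCOc4c(OC)c(OC)c3o2)cc1OCc1ccccc1 | intermediate
16 | 6-(chloromethoxy)-5,3'-bis(dichloroboryloxy)-7,8,4'-trimethoxyflavone | COc1ccc(-c2cc(=O)c3c(OB(Cl)Cl)c(OCCl)c(OC)c(OC)c3o2)cc1OB(Cl)Cl | intermediate (not isolated)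
17 | 5,6,3'-trihydroxy-7,8,4'-trimethoxyflavone (achiral) | COc1ccc(-c2cc(=O)c3c(O)c(O)c(OC)c(OC)c3o2)cc1O | target

Total step count: 8.
Longest linear sequence: 6 steps (steps 1, 2, 3, 4, 7, 8, from dillapiole). The isovanillin branch adds steps 5 and 6 in parallel.

Steps most likely to fail

Step 7. The C–I bond of 7 sits on a very electron-rich ring between two oxygens, so oxidative addition may lag. Reduction of the iodide, capture of the acylpalladium by diethylamine, or alkynylation without CO uptake followed by furan closure could then consume the partners. The fallback builds ring C from a chalcone, without palladium or CO, and sets out from phenol 6 and aldehyde 10. Friedel–Crafts/Fries C-acetylation of 6 at the same lone C–H (Ac2O, BF3·OEt2, 80 °C) should give 1-(5-hydroxy-6,7-dimethoxy-1,3-benzodioxol-4-yl)ethan-1-one F1. Claisen–Schmidt condensation of F1 with 10 (KOH, EtOH, rt) should give the 2'-hydroxychalcone (E)-3-[3-(benzyloxy)-4-methoxyphenyl]-1-(5-hydroxy-6,7-dimethoxy-1,3-benzodioxol-4-yl)prop-2-en-1-one F2. Oxidative cyclisation of F2 (I2 cat., DMSO, 130 °C) comes back to the route at 15.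

Step 8. The Lewis acid may also remove a methyl group, either at the crowded O7 or at O4' next to the boron-bound O3'. The acetal opening may stall halfway, or the 5,6-diol may be oxidised by air during work-up. The fallback unmasks the bridge by oxidation rather than by a Lewis acid, removes the benzyl group separately, and sets out from 15. Acetoxylation of the O–CH2–O carbon with Pb(OAc)4 (benzene, reflux) should raise it to the orthoformate level and give racemic 5,6-(acetoxymethylenedioxy)-3'-(benzyloxy)-7,8,4'-trimethoxyflavone F3. Mild hydrolysis (aq. AcOH, THF, 40 °C) should then give 3'-(benzyloxy)-5,6-dihydroxy-7,8,4'-trimethoxyflavone F4. Hydrogenolysis of F4 (H2, Pd/C, EtOAc/THF, rt) comes back to the route at 17.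

Step 4. Electron transfer from the pentaoxygenated phenol to the I+ donor could lead to oxidation to quinonoid material or to oxidative coupling, and this may compete with substitution. The fallback replaces the electrophilic iodination with a directed ortho-metalation and sets out from 6. Protection (MOMCl, iPr2NEt, CH2Cl2, 0 °C to rt) should give 4,5-dimethoxy-6-(methoxymethoxy)-1,3-benzodioxole F5. Lithiation of the only aromatic C–H, flanked by the OMOM group and the dioxole oxygen (n-BuLi, THF, −78 to −20 °C), and quenching with I2 should give 4-iodo-6,7-dimethoxy-5-(methoxymethoxy)-1,3-benzodioxole F6. Acidic methanolysis of F6 (HCl cat., MeOH, 40 °C) comes back to the route at 7.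

Further compounds
F1 | step 7 | 1-(5-hydroxy-6,7-dimethoxy-1,3-benzodioxol-4-yl)ethan-1-one | CC(=O)c1c(O)c(OC)c(OC)c2OCOc12
F2 | step 7 | (E)-3-[3-(benzyloxy)-4-methoxyphenyl]-1-(5-hydroxy-6,7-dimethoxy-1,3-benzodioxol-4-yl)prop-2-en-1-one | COc1ccc(/C=C/C(=O)c2c(O)c(OC)c(OC)c3OCOc23)cc1OCc1ccccc1
F3 | step 8 | 5,6-(acetoxymethylenedioxy)-3'-(benzyloxy)-7,8,4'-trimethoxyflavone (racemic at the acetal carbon) | COc1ccc(-c2cc(=O)c3c4OC(OC(C)=O)Oc4c(OC)c(OC)c3o2)cc1OCc1ccccc1
F4 | step 8 | 3'-(benzyloxy)-5,6-dihydroxy-7,8,4'-trimethoxyflavone | COc1ccc(-c2cc(=O)c3c(O)c(O)c(OC)c(OC)c3o2)cc1OCc1ccccc1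
F5 | step 4 | 4,5-dimethoxy-6-(methoxymethoxy)-1,3-benzodioxole | COCOc1cc2OCOc2c(OC)c1OC
F6 | step 4 | 4-iodo-6,7-dimethoxy-5-(methoxymethoxy)-1,3-benzodioxole | COCOc1c(I)c2OCOc2c(OC)c1OC
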